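## The problem

Compound 11 is an isoflavone: a benzene ring A fused to a 4-pyranone ring C, with a 2,4-dihydroxyphenyl ring B on C3. Ring A carries a substituent on every carbon, hydroxyls at C5 and C7 and 3-methylbut-2-enyl (prenyl) groups at C6 and C8, so nothing can be added to it late by aromatic substitution. There is no stereocentre and no alkene geometry to set, because each prenyl double bond ends in two methyl groups. What must be controlled is position: two prenyl groups on carbon and not on oxygen, and the aryl group on C3 and not on C2. The prenyl groups restrict the reagents, since each lies next to a phenol: acid closes 2,2-dimethylchroman rings, and electrophilic halogen, peracids, hydrogenation and strong oxidants attack the trisubstituted alkenes. The pyranone is opened by hydroxide at C2, and the four phenols need a mask that leaves under mild conditions. The feature that allows a short route is the place of C4: it is bonded to C4a, which lies between the oxygen-bearing carbons C5 and C8a. Read backwards, C4 is an aldehyde carbon ortho to a free phenol (the later O1), the pair that chelates rhodium and hands the aldehyde C–H bond to the metal; C3 and C2 are then the two carbons of an alkyne, and C2, which bears only hydrogen, can carry a removable silyl group.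

## Retrosynthesis

**11 from 10.** The last operation breaks no skeletal bond; the four O–CH2OCH3 bonds of 10 are cleaved. Methoxymethyl (MOM) is preferred to its neighbours: benzyl would need hydrogenolysis, which saturates the prenyl groups; methyl would need a boron trihalide, which cyclises them; phenolic silyl ethers ortho or para to a carbonyl group would be at risk from acetate at 80 °C in the annulation. The forward step needs acetal cleavage at an acidity that ortho-prenylphenols tolerate.

**10 from 9.** The C2–H bond is traced back to a C2–Si bond. The trimethylsilyl group of 9 has no place in the target. It is the handle meant to decide which way round the alkyne enters ring C, and it can be exchanged for hydrogen without touching alkenes or acetals. The forward step needs protodesilylation by fluoride without opening the pyranone.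

**9 from 4 and 8.** Ring C is cut at C4–C3 and O1–C2. This gives salicylaldehyde 4, which holds ring A with all six substituents, and arylsilylalkyne 8, which holds ring B, C3 and C2. The neighbouring cuts are weaker here. Cutting C3–C1' calls for electrophilic iodination at C3 with two prenyl groups present. Cutting only at C2 calls for a benzyl ketone to be built on the hindered ring A first. Both build ring C linearly on the more valuable half. The chosen cut is convergent: each half is two steps from purchased compounds, and ring C closes in the step that joins them. The forward reaction must activate the aldehyde C–H bond of a fully substituted, electron-rich salicylaldehyde, leave the prenyl groups alone in the presence of trivalent rhodium and Cu(OAc)2, and insert 8 so that the aryl group ends on C3.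

**8 from 6 and 7; 6 from 5.** The C(sp2)–C(sp) bond of 8 is cut by a Sonogashira disconnection to aryl bromide 6 and trimethylsilylacetylene 7. Bromide 6 is the bis-MOM ether of 4-bromoresorcinol 5. The purchased bromide already fixes the 1,2,4-pattern of ring B, so no regiochemistry has to be created. The forward coupling must work on an electron-rich, ortho-substituted aryl bromide.

**4 from 3; 3 from 1 and 2.** Two O–MOM bonds are removed from 4 to give trihydroxy aldehyde 3. The third hydroxyl stays free because it is hydrogen-bonded to the aldehyde, and it is exactly the phenol that rhodium needs. The two ring–CH2 bonds of 3 are then cut to 2,4,6-trihydroxybenzaldehyde 1 and two molecules of prenyl bromide 2. Ring 1 has only two free carbons, each activated by three phenoxide oxygens, so an aromatic dialkylated product can only be 3. The price is modest selectivity between C-alkylation, O-alkylation and over-alkylation, accepted in the first step on the cheapest materials. A cleaner way to 4, by repeated directed ortho-metalation of a fully protected benzenetriol, is three steps longer and is held in reserve.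

## Roads not taken

**Alternative 1:** The prenyl–ring bonds C6–CH2 and C8–CH2 are cut last. The 5,7-bis(2-methylbut-3-en-2-yl) ether A2 would be heated in N,N-diethylaniline, and two aromatic Claisen rearrangements would give the 6,8-diprenyl compound A1. No ring is formed, and removal of two silyl ethers would finish the synthesis.
- Merits: the [3,3] shift turns a 1,1-dimethylallyl ether into a linear prenyl group on carbon without any metal. The isoflavone core of A2 can be assembled by fully established chemistry before a sensitive alkene is present. In that respect this road is safer than the chosen plan, whose ring-forming step depends on an orientation that has not been shown.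
- Weak points: A2 itself. Tertiary allyl ethers are not available by simple alkylation; each oxygen needs a tertiary propargyl electrophile and a semi-hydrogenation. The C5 hydroxyl, hydrogen-bonded to the C4 carbonyl, is the least reactive phenol of the molecule. The rearrangement is also ambiguous: the C7 ether can go to C8 or C6, whereas the C5 ether has only C6. If the C7 group takes C6, the C5 group is left with a para shift or loss of isoprene. At the temperature needed, the new ortho-prenylphenols can cyclise.
- Comparison: the chosen plan places both prenyl groups in step 1 on a ring with only two free positions, so no such ambiguity exists, and it is clearly shorter than any sequence through A2 and A1.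

**Alternative 2:** Ring A is cut at C5–C6 and traced to pyranone keto ester A4, in which rings C and B are complete and C5 is an ester carbon on C4a. The dianion of A4, made with LiN(i-Pr)2, would attack the ester through C6 in a Dieckmann-type closure. Enolisation would aromatise ring A to the 5,7-diol A3, and acid would remove the two MOM groups.
- Merits: the carbon chain fixes the positions of both prenyl groups, no aromatic substitution is needed, and the 5,7-hydroxyls appear unprotected. No step depends on the orientation of an alkyne insertion, and on that point this road is better than the chosen plan.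
- Weak points: A4 is a 2,3,5-trisubstituted 4-pyranone with a branched, doubly prenylated side chain, and no short preparation of it is in sight. The base must deprotonate the C6 methylene in the presence of the more acidic C8 methine, hence the dianion. 4-Pyranones are themselves electrophilic at C2 towards amide bases and enolates.
- Comparison: this road spends most of its steps building, by the hardest chemistry, the ring that the chosen plan obtains from 1 in two steps.

**Alternative 3:** Ring B is taken apart completely. The bonds C1'–C2', C2'–C3', C4'–C5' and C5'–C6' lead back to the chromonyl vinyl diazoketone A6 and the siloxyalkyne A7. Irradiation of A6 would trigger a Wolff rearrangement to a vinylketene. [2+2] cycloaddition with A7 would give a cyclobutenone, and four-electron ring opening, 6π-electrocyclisation and tautomerisation would give resorcinol A5, with the free hydroxyl at C2' and the silyl ether at C4'.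
- Merits: the oxygen pattern of ring B follows from the mechanism, the two ring B oxygens come out differentiated, and C3 carries its substituent before ring B exists, so the C2/C3 question never arises. On that point it is better than the chosen plan.
- Weak points: ring B is a resorcinol, the one part that can be bought (5), and it would be built here by four C–C bonds. Beyond rings A and C, A6 needs a formylation at C3, an olefination and a diazo transfer. The chromone absorbs where the diazoketone is irradiated, so photochemistry at C2–C3 and at the prenyl alkenes is a risk. A7 is a sensitive reagent, and two different deprotections remain after the key step.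
- Comparison: the chosen plan buys ring B and spends its one uncertain step on ring C instead.

Key step: step 5

Assumption: 1, 2, 5 and 7 are purchased; the target has no stereocentre, so no step has to set configuration.

## Steps

Step 1
Reactants: 1 2,4,6-trihydroxybenzaldehyde; 2 prenyl bromide (1-bromo-3-methylbut-2-ene)
Product: 3 2,4,6-trihydroxy-3,5-bis(3-methylbut-2-enyl)benzaldehyde
Conditions: 2 (2.2 equiv), KOH (10% aq., 3 equiv), 0 °C to rt, N2
Reagents that add atoms: none
Why: C-alkylation of a phloroglucinol phenoxide by an allylic bromide in water, the reaction used to make diprenylated acylphloroglucinols; the protic medium solvates the oxygens and sends the soft electrophile to the ring carbons, and since only C3 and C5 carry hydrogen the aromatic dialkylated product can only be 3.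

Step 2
Reactants: 3 2,4,6-trihydroxy-3,5-bis(3-methylbut-2-enyl)benzaldehyde
Product: 4 2-hydroxy-4,6-bis(methoxymethoxy)-3,5-bis(3-methylbut-2-enyl)benzaldehyde
Conditions: MOMCl (2.3 equiv), i-Pr2NEt (3 equiv), CH2Cl2, 0 °C to rt
Reagents that add atoms: chloromethyl methyl ether (MOMCl), COCCl
Why: O-alkylation of phenols with an α-chloro ether; the C4 hydroxyl and one of the two equivalent ortho hydroxyls react, while the last ortho hydroxyl is held in a hydrogen bond to the aldehyde and stays free, the usual outcome with 2,4,6-trihydroxyaryl carbonyl compounds.

Step 3
Reactants: 5 4-bromoresorcinol (4-bromobenzene-1,3-diol)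
Product: 6 1-bromo-2,4-bis(methoxymethoxy)benzene
Conditions: MOMCl (2.5 equiv), i-Pr2NEt (3 equiv), CH2Cl2, 0 °C to rt
Reagents that add atoms: chloromethyl methyl ether (MOMCl), COCCl
Why: Standard formation of aryl MOM ethers; both phenols must be masked because free phenols would bind copper and rhodium in steps 4 and 5, and the acetals are stable to amines, palladium, fluoride and acetate.

Step 4
Reactants: 6 1-bromo-2,4-bis(methoxymethoxy)benzene; 7 trimethylsilylacetylene (ethynyl(trimethyl)silane)
Product: 8 [2,4-bis(methoxymethoxy)phenyl]ethynyl(trimethyl)silane
Conditions: 7 (1.3 equiv), PdCl2(PhCN)2 (3 mol%), [HP(t-Bu)3]BF4 (6 mol%), CuI (2 mol%), i-Pr2NH, dioxane, rt to 45 °C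
Reagents that add atoms: none
Why: Sonogashira coupling; the bulky, electron-rich P(t-Bu)3 ligand lets zerovalent palladium add to the electron-rich ortho-alkoxy aryl bromide near room temperature, which keeps the volatile alkyne in solution and the C–Si bond intact in the amine medium.

Step 5
Reactants: 4 2-hydroxy-4,6-bis(methoxymethoxy)-3,5-bis(3-methylbut-2-enyl)benzaldehyde; 8 [2,4-bis(methoxymethoxy)phenyl]ethynyl(trimethyl)silane
Product: 9 5,7-bis(methoxymethoxy)-3-[2,4-bis(methoxymethoxy)phenyl]-6,8-bis(3-methylbut-2-enyl)-2-(trimethylsilyl)chromen-4-one
Conditions: 8 (1.3 equiv), [Cp*RhCl2]2 (2.5 mol%), Cu(OAc)2 (2.1 equiv), ClCH2CH2Cl, 80 °C, N2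
Reagents that add atoms: none
Why: Cu(OAc)2 turns the chloride dimer into Cp*Rh(OAc)2, the phenol of 4 binds trivalent rhodium as a phenoxide, and acetate-assisted cleavage of the aldehyde C–H bond gives a five-membered acylrhodium chelate. Alkyne 8 inserts into the rhodium–acyl bond (C4–C3) to give a seven-membered oxarhodacycle, and C–O reductive elimination (O1–C2) closes the six-membered ring C in a formal [4+2] oxidative annulation, after which two equivalents of Cu(OAc)2 return monovalent rhodium to the trivalent state. The closest known reaction is the rhodium-catalysed oxidative coupling of salicylaldehydes with internal alkynes to 2,3-disubstituted chromones with Cu(OAc)2 as oxidant. The selectivity needed is the orientation of insertion: the acyl carbon must bond to the aryl-bearing alkyne carbon and rhodium to the silyl-bearing one, against the usual tendency of an aryl group to end next to the ring oxygen, and this sense has not been demonstrated for a 1-aryl-2-silylalkyne in this annulation. It is expected because the large SiMe3 group prefers the long Rh–C bond to the short forming C–C bond and because a metal–carbon bond α to silicon is stabilised, the same bias that places silicon next to the heteroatom in palladium-catalysed heteroannulations of arylsilylalkynes. Ring A has no C–H bond, so the chelated metal can reach only the aldehyde hydrogen, and the mirror plane of the parent ring removes any question of which oxygen closes the ring. The aprotic solvent and the absence of silver salts protect the alkynyl C–Si bond before insertion, and loss of silicon after ring closure would only give 10 early. No stereocentre is formed.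

Step 6
Reactants: 9 5,7-bis(methoxymethoxy)-3-[2,4-bis(methoxymethoxy)phenyl]-6,8-bis(3-methylbut-2-enyl)-2-(trimethylsilyl)chromen-4-one
Product: 10 5,7-bis(methoxymethoxy)-3-[2,4-bis(methoxymethoxy)phenyl]-6,8-bis(3-methylbut-2-enyl)chromen-4-one
Conditions: TBAF·3H2O (1.2 equiv), THF, 0 °C to rt
Reagents that add atoms: none
Why: Fluoride-induced protodesilylation of a vinylsilane whose carbon is bonded to the ring oxygen and is the β-carbon of a vinylogous ester: fluoride adds to silicon and the developing C2 carbanion is protonated by the hydrate water; acetals and prenyl groups are inert to fluoride, and low temperature with a small excess limits attack of hydroxide at C2.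

Step 7
Reactants: 10 5,7-bis(methoxymethoxy)-3-[2,4-bis(methoxymethoxy)phenyl]-6,8-bis(3-methylbut-2-enyl)chromen-4-one
Product: 11 5,7-dihydroxy-3-(2,4-dihydroxyphenyl)-6,8-bis(3-methylbut-2-enyl)chromen-4-one
Conditions: HCl (3 M aq.), MeOH, 40 °C
Reagents that add atoms: none
Why: Acid-catalysed acetal exchange with methanol frees the four phenols and gives dimethoxymethane, the customary last step for prenylated polyphenols; mild temperature and stopping at full conversion keep the slower acid-catalysed addition of the C5 and C7 hydroxyls to the prenyl double bonds in check.

## Compound list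

1 | 2,4,6-trihydroxybenzaldehyde | O=Cc1c(O)cc(O)cc1O | starting material
2 | prenyl bromide (1-bromo-3-methylbut-2-ene) | CC(C)=CCBr | starting material
3 | 2,4,6-trihydroxy-3,5-bis(3-methylbut-2-enyl)benzaldehyde | O=Cc1c(O)c(CC=C(C)C)c(O)c(CC=C(C)C)c1O | intermediate
4 | 2-hydroxy-4,6-bis(methoxymethoxy)-3,5-bis(3-methylbut-2-enyl)benzaldehyde | O=Cc1c(O)c(CC=C(C)C)c(OCOC)c(CC=C(C)C)c1OCOC | intermediate
5 | 4-bromoresorcinol (4-bromobenzene-1,3-diol) | Oc1ccc(Br)c(O)c1 | starting material
6 | 1-bromo-2,4-bis(methoxymethoxy)benzene | COCOc1ccc(Br)c(OCOC)c1 | intermediate
7 | trimethylsilylacetylene (ethynyl(trimethyl)silane) | C#C[Si](C)(C)C | starting material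
8 | [2,4-bis(methoxymethoxy)phenyl]ethynyl(trimethyl)silane | C[Si](C)(C)C#Cc1ccc(OCOC)cc1OCOC | intermediate
9 | 5,7-bis(methoxymethoxy)-3-[2,4-bis(methoxymethoxy)phenyl]-6,8-bis(3-methylbut-2-enyl)-2-(trimethylsilyl)chromen-4-one | CC(C)=CCc1c(OCOC)c(CC=C(C)C)c2oc([Si](C)(C)C)c(-c3ccc(OCOC)cc3OCOC)c(=O)c2c1OCOC | intermediate
10 | 5,7-bis(methoxymethoxy)-3-[2,4-bis(methoxymethoxy)phenyl]-6,8-bis(3-methylbut-2-enyl)chromen-4-one | CC(C)=CCc1c(OCOC)c(CC=C(C)C)c2occ(-c3ccc(OCOC)cc3OCOC)c(=O)c2c1OCOC | intermediate
11 | 5,7-dihydroxy-3-(2,4-dihydroxyphenyl)-6,8-bis(3-methylbut-2-enyl)chromen-4-one (EANPDB:LEGU_00069) | CC(C)=CCc1c(O)c(CC=C(C)C)c2occ(-c3ccc(O)cc3O)c(=O)c2c1O | target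

## Step count and least certain steps

Total: 7 steps. Longest linear sequence: 5 steps (steps 1, 2, 5, 6, 7); steps 3 and 4 form the second branch.

**Step 5 (key step).** The most likely failure is insertion of the alkyne in the opposite orientation, with aryl next to the ring oxygen, because the silicon-directed sense has not been shown for this annulation. Second, the hindered alkyne may insert slowly, so that decarbonylation of the acylrhodium species or copper-mediated oxidative cyclisation of the C3 prenyl group onto the free phenol takes over. Third, the alkyne may lose silicon before insertion and then homocouple. The orientation has to be proven on 10 before material is committed; a long-range C–H correlation from H-2 to C8a distinguishes the two skeletons.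

The fallback sets out from 4 and 6 and returns at 10, using the established iodochromone cross-coupling route to isoflavones. Grignard addition of MeMgBr (excess, THF, 0 °C) to 4 gives the racemic carbinol 1-[2-hydroxy-4,6-bis(methoxymethoxy)-3,5-bis(3-methylbut-2-enyl)phenyl]ethanol F1. MnO2 in CH2Cl2 oxidises this benzylic alcohol to 1-[2-hydroxy-4,6-bis(methoxymethoxy)-3,5-bis(3-methylbut-2-enyl)phenyl]ethanone F2. Condensation with N,N-dimethylformamide dimethyl acetal gives the enaminone (E)-3-(dimethylamino)-1-[2-hydroxy-4,6-bis(methoxymethoxy)-3,5-bis(3-methylbut-2-enyl)phenyl]prop-2-en-1-one F3. Iodine (one equivalent) and pyridine in CHCl3 at 0 °C cyclise it to 3-iodo-5,7-bis(methoxymethoxy)-6,8-bis(3-methylbut-2-enyl)chromen-4-one F4; the enaminone is far more nucleophilic than the prenyl double bonds, which is why iodine is not used in excess. Bromine–lithium exchange on 6 (n-BuLi, THF, −78 °C), quenching with B(Oi-Pr)3 and aqueous work-up give [2,4-bis(methoxymethoxy)phenyl]boronic acid F5. Suzuki–Miyaura coupling of F4 with F5 (Pd(PPh3)4, Na2CO3, DME–water, 80 °C) gives 10, and the route continues with step 7.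

**Step 1.** The likely failure is poor selectivity of the alkylation: a second alkylation at an already substituted ring carbon (loss of aromaticity), alkylation on oxygen, and stopping after one prenyl group. Together these can leave little of the 3,5-dialkylated aldehyde and make its purification laborious.

The fallback sets out from 2 and returns at 4. It replaces the polyphenoxide alkylation by three directed ortho-metalations. Purchased phloroglucinol is converted with NaH and MOMCl in DMF into 1,3,5-tris(methoxymethoxy)benzene F6. Lithiation between two acetal oxygens (n-BuLi, THF, 0 °C) and alkylation with 2 in the presence of CuI (10 mol%) gives 1,3,5-tris(methoxymethoxy)-2-(3-methylbut-2-enyl)benzene F7. A second round gives 1,3,5-tris(methoxymethoxy)-2,4-bis(3-methylbut-2-enyl)benzene F8. A third lithiation quenched with DMF gives 2,4,6-tris(methoxymethoxy)-3,5-bis(3-methylbut-2-enyl)benzaldehyde F9. MgBr2·OEt2 in Et2O–toluene, held between the aldehyde oxygen and one of the two equivalent neighbouring acetal oxygens, removes that single MOM group and gives 4, from which step 5 follows.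

**Step 6.** Two processes threaten this step: conjugate addition of hydroxide (from wet fluoride) at C2 with opening of ring C, or a C–Si bond that resists fluoride at room temperature, since the C2 carbanion is only moderately stabilised.

The fallback sets out from 9 and returns at 10 and makes deliberate use of the ring opening. KOH in aqueous ethanol at reflux opens ring C at C2 and cleaves the C2–C3 bond, the classical alkaline degradation of isoflavones. This gives the deoxybenzoin 2-[2,4-bis(methoxymethoxy)phenyl]-1-[2-hydroxy-4,6-bis(methoxymethoxy)-3,5-bis(3-methylbut-2-enyl)phenyl]ethanone F10, with C2 leaving as formate and silicon as silanol. Heating F10 with N,N-dimethylformamide dimethyl acetal in toluene puts C2 back as a CH group and recloses ring C to 10.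

**Step 7.** Once the phenols are free, acid can add the C5 or C7 hydroxyl to a neighbouring prenyl double bond (closure of a 2,2-dimethylchroman ring) or add HCl or methanol across the alkenes, if the reaction runs too long or too warm.

The fallback sets out from 10 and returns at 11. It replaces protic solvolysis by silyl transfer under buffered, aprotic conditions. TMSOTf and 2,2'-bipyridyl in CH2Cl2 at 0 °C convert the four aryl MOM ethers into the tetrakis(trimethylsilyl) ether 3-[2,4-bis(trimethylsilyloxy)phenyl]-6,8-bis(3-methylbut-2-enyl)-5,7-bis(trimethylsilyloxy)chromen-4-one F11, in which no free hydroxyl can add to an alkene. Water at neutral pH then hydrolyses the silyl ethers to 11.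

## Further compounds

F1 | step 5 | 1-[2-hydroxy-4,6-bis(methoxymethoxy)-3,5-bis(3-methylbut-2-enyl)phenyl]ethanol (racemic) | CC(O)c1c(O)c(CC=C(C)C)c(OCOC)c(CC=C(C)C)c1OCOC
F2 | step 5 | 1-[2-hydroxy-4,6-bis(methoxymethoxy)-3,5-bis(3-methylbut-2-enyl)phenyl]ethanone | CC(=O)c1c(O)c(CC=C(C)C)c(OCOC)c(CC=C(C)C)c1OCOC
F3 | step 5 | (E)-3-(dimethylamino)-1-[2-hydroxy-4,6-bis(methoxymethoxy)-3,5-bis(3-methylbut-2-enyl)phenyl]prop-2-en-1-one | CN(C)/C=C/C(=O)c1c(O)c(CC=C(C)C)c(OCOC)c(CC=C(C)C)c1OCOC
F4 | step 5 | 3-iodo-5,7-bis(methoxymethoxy)-6,8-bis(3-methylbut-2-enyl)chromen-4-one | CC(C)=CCc1c(OCOC)c(CC=C(C)C)c2occ(I)c(=O)c2c1OCOC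
F5 | step 5 | [2,4-bis(methoxymethoxy)phenyl]boronic acid | COCOc1ccc(B(O)O)c(OCOC)c1
F6 | step 1 | 1,3,5-tris(methoxymethoxy)benzene | COCOc1cc(OCOC)cc(OCOC)c1
F7 | step 1 | 1,3,5-tris(methoxymethoxy)-2-(3-methylbut-2-enyl)benzene | COCOc1cc(OCOC)c(CC=C(C)C)c(OCOC)c1
F8 | step 1 | 1,3,5-tris(methoxymethoxy)-2,4-bis(3-methylbut-2-enyl)benzene | COCOc1cc(OCOC)c(CC=C(C)C)c(OCOC)c1CC=C(C)C
F9 | step 1 | 2,4,6-tris(methoxymethoxy)-3,5-bis(3-methylbut-2-enyl)benzaldehyde | O=Cc1c(OCOC)c(CC=C(C)C)c(OCOC)c(CC=C(C)C)c1OCOC
F10 | step 6 | 2-[2,4-bis(methoxymethoxy)phenyl]-1-[2-hydroxy-4,6-bis(methoxymethoxy)-3,5-bis(3-methylbut-2-enyl)phenyl]ethanone | O=C(Cc1ccc(OCOC)cc1OCOC)c1c(O)c(CC=C(C)C)c(OCOC)c(CC=C(C)C)c1OCOC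
F11 | step 7 | 3-[2,4-bis(trimethylsilyloxy)phenyl]-6,8-bis(3-methylbut-2-enyl)-5,7-bis(trimethylsilyloxy)chromen-4-one | CC(C)=CCc1c(O[Si](C)(C)C)c(CC=C(C)C)c2occ(-c3ccc(O[Si](C)(C)C)cc3O[Si](C)(C)C)c(=O)c2c1O[Si](C)(C)C
A1 | alternative 1 | 2',4'-bis(tert-butyldimethylsilyloxy)-5,7-dihydroxy-6,8-bis(3-methylbut-2-enyl)isoflavone | CC(C)=CCc1c(O)c(CC=C(C)C)c2occ(-c3ccc(O[Si](C)(C)C(C)(C)C)cc3O[Si](C)(C)C(C)(C)C)c(=O)c2c1O
A2 | alternative 1 | 2',4'-bis(tert-butyldimethylsilyloxy)-5,7-bis(2-methylbut-3-en-2-yloxy)isoflavone | C=CC(C)(C)Oc1cc(OC(C)(C)C=C)c2c(=O)c(-c3ccc(O[Si](C)(C)C(C)(C)C)cc3O[Si](C)(C)C(C)(C)C)coc2c1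
A3 | alternative 2 | 5,7-dihydroxy-2',4'-bis(methoxymethoxy)-6,8-bis(3-methylbut-2-enyl)isoflavone | CC(C)=CCc1c(O)c(CC=C(C)C)c2occ(-c3ccc(OCOC)cc3OCOC)c(=O)c2c1O
A4 | alternative 2 | methyl 5-[2,4-bis(methoxymethoxy)phenyl]-2-(2,10-dimethyl-6-oxoundeca-2,9-dien-5-yl)-4-oxo-4H-pyran-3-carboxylate (racemic) | COC(=O)c1c(C(CC=C(C)C)C(=O)CCC=C(C)C)occ(-c2ccc(OCOC)cc2OCOC)c1=O
A5 | alternative 3 | 2'-hydroxy-5,7-bis(methoxymethoxy)-6,8-bis(3-methylbut-2-enyl)-4'-(triisopropylsiloxy)isoflavone | CC(C)=CCc1c(OCOC)c(CC=C(C)C)c2occ(-c3ccc(O[Si](C(C)C)(C(C)C)C(C)C)cc3O)c(=O)c2c1OCOC
A6 | alternative 3 | (E)-1-diazo-4-[5,7-bis(methoxymethoxy)-6,8-bis(3-methylbut-2-enyl)-4-oxo-4H-chromen-3-yl]but-3-en-2-one | [N-]=[N+]=CC(=O)/C=C/c1coc2c(CC=C(C)C)c(OCOC)c(CC=C(C)C)c(OCOC)c2c1=O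
A7 | alternative 3 | ethynyloxy(triisopropyl)silane | C#CO[Si](C(C)C)(C(C)C)C(C)C
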